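**Retrosynthetic overview**
1. Target ⇒ desilylation and C17 oxidation ⇒ Stille union at C7–C8 of a lactone vinylstannane (fragment A, C1–C7) with a Z-vinyl iodide acid (fragment BC, C8–C24).
2. Fragment BC ⇒ Julia–Kocienski olefination at C12=C13 of a PT-sulfone (fragment B, C8–C12) with an enal (fragment C, C13–C24).
3. Fragment A: the only ring, the 5,6-dihydro-2H-pyran-2-one, is closed early by ring-closing metathesis of the acrylate of an anti-crotylation product of (E)-3-stannylacrolein.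
4. Fragment C ⇒ Evans syn-aldol (C16–C17; the auxiliary carbonyl becomes the CH2OH), Brown anti-crotylation (C18–C19), Evans alkylation (C20); the C13 oxygen comes from an SeO2 allylic oxidation.
5. Fragment B ⇒ Evans alkylation (C10) and Stork–Zhao iodo-olefination (C8=C9, Z).

Assumption: the configuration is taken exactly as written in the SMILES; numbering the chain from the lactone carbonyl (C1) to the acid carbon (C24) this is 4S,5R,6E,8Z,10S,12E,14E,16S,18R,19R,20R,22E, i.e. a trans-4,5-disubstituted lactone and an anti,anti C18–C20 triad.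

**Fragment A (C1–C7)**

Step 1
Reactants: 1 prop-2-yn-1-ol
Product: 2 (2E)-3-(tributylstannyl)prop-2-en-1-ol
Conditions: Bu3SnH, AIBN (cat.), neat, 80 °C; chromatography to remove the Z and 2-stannyl isomers
Reagents that add atoms: tributyltin hydride, CCCC[SnH](CCCC)CCCC
Why: Radical hydrostannation puts tin on the terminal carbon and the reversible stannyl-radical addition equilibrates to the E-vinylstannane that carries the C6=C7 geometry.

Step 2
Reactants: 2 (2E)-3-(tributylstannyl)prop-2-en-1-ol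
Product: 3 (2E)-3-(tributylstannyl)prop-2-enal
Conditions: MnO2, CH2Cl2, rt
Reagents that add atoms: none
Why: MnO2 allylic oxidation stops at the enal and leaves the vinylstannane untouched.

Step 3
Reactants: 3 (2E)-3-(tributylstannyl)prop-2-enal
Product: 5 (1E,3S,4S)-4-methyl-1-(tributylstannyl)hexa-1,5-dien-3-ol, via borinate ester 4 (not isolated)
Conditions: trans-but-2-ene, KOtBu, n-BuLi, THF, −78 to −45 °C; (−)-Ipc2BOMe, −78 °C; BF3·OEt2; then 3, −78 °C; NaBO3·4H2O, THF/H2O, rt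
Reagents that add atoms: (E)-but-2-enyl-diisopinocampheylborane (made in the flask from trans-but-2-ene, C/C=C/C), C/C=C/CB([C@@H]1C[C@@H]2C[C@H]([C@H]1C)C2(C)C)[C@@H]1C[C@@H]2C[C@H]([C@H]1C)C2(C)C
Why: Brown asymmetric crotylboration through a chair Zimmerman–Traxler transition state: the E-crotyl unit gives the anti relationship and the Ipc ligands of the (+)-α-pinene series select the aldehyde face, setting C5 and C4 of the target (3S,4S here).

Step 4
Reactants: 5 (1E,3S,4S)-4-methyl-1-(tributylstannyl)hexa-1,5-dien-3-ol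
Product: 6 (1E,3S,4S)-4-methyl-1-(tributylstannyl)hexa-1,5-dien-3-yl prop-2-enoate
Conditions: acryloyl chloride, Et3N, DMAP (cat.), CH2Cl2, −78 to 0 °C
Reagents that add atoms: acryloyl chloride, C=CC(=O)Cl
Why: O-acylation of the secondary allylic alcohol installs the acrylate for ring closure without touching a stereocentre.

Step 5
Reactants: 6 (1E,3S,4S)-4-methyl-1-(tributylstannyl)hexa-1,5-dien-3-yl prop-2-enoate
Product: 7 (5S,6S)-5-methyl-6-[(E)-2-(tributylstannyl)ethenyl]-5,6-dihydro-2H-pyran-2-one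
Conditions: second-generation Grubbs catalyst RuCl2(=CHPh)(H2IMes)(PCy3) (5 mol%), CH2Cl2 (5 mM), 40 °C
Reagents that add atoms: none
Why: Ring-closing metathesis between the acrylate and the monosubstituted vinyl group closes the six-membered α,β-unsaturated lactone with loss of ethene, and the bulky internal stannyl alkene is not a competent metathesis partner.

**Fragment B (C8–C12)**

Step 6
Reactants: 8 (4R)-4-benzyl-3-propanoyl-1,3-oxazolidin-2-one
Product: 10 tert-butyl (3S)-4-[(4R)-4-benzyl-2-oxo-1,3-oxazolidin-3-yl]-3-methyl-4-oxobutanoate, via sodium enolate 9 (not isolated)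
Conditions: NaHMDS, THF, −78 °C; BrCH2CO2tBu, −78 to −40 °C
Reagents that add atoms: tert-butyl bromoacetate, BrCC(=O)OC(C)(C)C
Why: Evans asymmetric alkylation: the chelated Z-enolate is alkylated on the face opposite the benzyl group, which sets C10 of the target (3S here).

Step 7
Reactants: 10 alkylated imide
Product: 11 tert-butyl (3S)-4-hydroxy-3-methylbutanoate
Conditions: LiBH4, MeOH (1 equiv), THF, 0 °C
Reagents that add atoms: none
Why: LiBH4 reductively cleaves the activated imide much faster than the tert-butyl ester and does not touch the stereocentre.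

Step 8
Reactants: 11 tert-butyl (3S)-4-hydroxy-3-methylbutanoate
Product: 12 tert-butyl (3S)-3-methyl-4-oxobutanoate
Conditions: Dess–Martin periodinane, CH2Cl2, rt; used at once
Reagents that add atoms: none
Why: Dess–Martin oxidation gives the α-methyl aldehyde under neutral conditions that avoid epimerisation.

Step 9
Reactants: 12 tert-butyl (3S)-3-methyl-4-oxobutanoate
Product: 13 tert-butyl (3S,4Z)-5-iodo-3-methylhex-4-enoate
Conditions: EtPPh3I, n-BuLi, THF, rt; I2, −78 °C; NaHMDS, −20 °C; then 12, −78 °C to rt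
Reagents that add atoms: ethyltriphenylphosphonium iodide, CC[P+](c1ccccc1)(c1ccccc1)c1ccccc1.[I-]; iodine, [I][I]
Why: Stork–Zhao-type Wittig olefination with the non-stabilised α-iodo ylide gives, under kinetic control, the Z-trisubstituted vinyl iodide with iodine cis to the chain (the future C8=C9 geometry).

Step 10
Reactants: 13 tert-butyl (3S,4Z)-5-iodo-3-methylhex-4-enoate
Product: 14 (3S,4Z)-5-iodo-3-methylhex-4-en-1-ol
Conditions: DIBAL-H (iBu2AlH, 2.5 equiv), CH2Cl2, −78 to 0 °C; Rochelle salt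
Reagents that add atoms: none
Why: Hydride reduction of the ester to the primary alcohol, to which the vinyl iodide is inert.

Step 11
Reactants: 14 (3S,4Z)-5-iodo-3-methylhex-4-en-1-ol
Product: 15 5-{[(3S,4Z)-5-iodo-3-methylhex-4-en-1-yl]sulfanyl}-1-phenyl-1H-tetrazole
Conditions: 1-phenyl-1H-tetrazole-5-thiol, PPh3, DIAD, THF, 0 °C to rt
Reagents that add atoms: 1-phenyl-1H-tetrazole-5-thiol, Sc1nnnn1-c1ccccc1
Why: Mitsunobu thioetherification of the primary alcohol with the acidic heteroaryl thiol.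

Step 12
Reactants: 15 PT-sulfide
Product: 16 5-{[(3S,4Z)-5-iodo-3-methylhex-4-en-1-yl]sulfonyl}-1-phenyl-1H-tetrazole
Conditions: (NH4)6Mo7O24·4H2O (cat.), 30% H2O2, EtOH, 0 °C to rt
Reagents that add atoms: hydrogen peroxide, OO
Why: Molybdate-catalysed sulfide-to-sulfone oxidation, in which the electron-poor iodoalkene is not epoxidised.

**Fragment C (C13–C24)**

Step 13
Reactants: 17 ethyl 3-methylbut-2-enoate
Product: 18 ethyl (2E)-4-bromo-3-methylbut-2-enoate
Conditions: NBS, AIBN (cat.), PhCF3, 85 °C; chromatography to isolate the E isomer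
Reagents that add atoms: N-bromosuccinimide, O=C1CCC(=O)N1Br
Why: Wohl–Ziegler allylic bromination, from which the E isomer (bromomethyl trans to the ester) is separated and fixes the C22=C23 geometry.

Step 14
Reactants: 19 (4S)-4-benzyl-3-propanoyl-1,3-oxazolidin-2-one; 18 ethyl (2E)-4-bromo-3-methylbut-2-enoate
Product: 21 ethyl (2E,5R)-6-[(4S)-4-benzyl-2-oxo-1,3-oxazolidin-3-yl]-3,5-dimethyl-6-oxohex-2-enoate, via sodium enolate 20 (not isolated)
Conditions: NaHMDS, THF, −78 °C; 18, −78 to −40 °C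
Reagents that add atoms: none
Why: Evans asymmetric alkylation by direct SN2 attack on the allylic bromide (the β,β-disubstituted enoate resists conjugate addition), opposite the benzyl group, sets C20 (5R here).

Step 15
Reactants: 21 alkylated imide
Product: 22 ethyl (2E,5R)-6-hydroxy-3,5-dimethylhex-2-enoate
Conditions: LiBH4, MeOH (1 equiv), Et2O, 0 °C, 1 h
Reagents that add atoms: none
Why: Chemoselective hydride cleavage of the activated imide, which the deactivated β,β-disubstituted enoate survives at 0 °C.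

Step 16
Reactants: 22 ethyl (2E,5R)-6-hydroxy-3,5-dimethylhex-2-enoate
Product: 23 ethyl (2E,5R)-3,5-dimethyl-6-oxohex-2-enoate
Conditions: Dess–Martin periodinane, CH2Cl2, rt; used at once
Reagents that add atoms: none
Why: Dess–Martin oxidation to the α-methyl aldehyde without epimerisation.

Step 17
Reactants: 23 ethyl (2E,5R)-3,5-dimethyl-6-oxohex-2-enoate
Product: 25 ethyl (2E,5R,6R,7S)-6-hydroxy-3,5,7-trimethylnona-2,8-dienoate, via borinate ester 24 (not isolated)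
Conditions: trans-but-2-ene, KOtBu, n-BuLi, THF, −78 to −45 °C; (−)-Ipc2BOMe, −78 °C; BF3·OEt2; then 23, −78 °C; NaBO3·4H2O, THF/H2O, rt
Reagents that add atoms: (E)-but-2-enyl-diisopinocampheylborane (made in the flask from trans-but-2-ene, C/C=C/C), C/C=C/CB([C@@H]1C[C@@H]2C[C@H]([C@H]1C)C2(C)C)[C@@H]1C[C@@H]2C[C@H]([C@H]1C)C2(C)C
Why: Reagent-controlled Brown crotylboration: the E-crotyl unit gives C18/C19 anti and the Ipc ligands override the α-stereocentre to give the C19/C20 anti (anti-Felkin) isomer, completing the anti,anti triad.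

Step 18
Reactants: 25 homoallylic alcohol
Product: 26 ethyl (2E,5R,6R,7S)-6-[(tert-butyldimethylsilyl)oxy]-3,5,7-trimethylnona-2,8-dienoate
Conditions: TBSOTf, 2,6-lutidine, CH2Cl2, −78 to 0 °C
Reagents that add atoms: tert-butyldimethylsilyl trifluoromethanesulfonate, CC(C)(C)[Si](C)(C)OS(=O)(=O)C(F)(F)F
Why: The reactive silyl triflate protects the hindered C19 hydroxyl as a robust silyl ether.

Step 19
Reactants: 26 TBS ether
Product: 28 ethyl (2E,5R,6R,7R)-6-[(tert-butyldimethylsilyl)oxy]-3,5,7-trimethyl-8-oxooct-2-enoate, via diol 27 (not isolated)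
Conditions: OsO4 (2 mol%), NMO, acetone/H2O, rt; then NaIO4, THF/pH 7 buffer, 0 °C; used at once
Reagents that add atoms: osmium tetroxide (catalytic oxygen carrier), O=[Os](=O)(=O)=O; 4-methylmorpholine N-oxide, C[N+]1([O-])CCOCC1; water, O
Why: Upjohn dihydroxylation takes the monosubstituted alkene in preference to the electron-poor trisubstituted enoate, and periodate glycol cleavage then gives the C17 aldehyde under neutral conditions.

Step 20
Reactants: 29 4-methylpent-3-enoic acid; 30 (4R)-4-benzyl-1,3-oxazolidin-2-one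
Product: 32 (4R)-4-benzyl-3-(4-methylpent-3-enoyl)-1,3-oxazolidin-2-one, via mixed pivalic anhydride 31 (not isolated)
Conditions: PivCl, Et3N, THF, −20 °C; then 30, LiCl, rt
Reagents that add atoms: none
Why: Mixed-anhydride N-acylation of the oxazolidinone under mild conditions that do not move the β,γ-double bond.

Step 21
Reactants: 32 (4R)-4-benzyl-3-(4-methylpent-3-enoyl)-1,3-oxazolidin-2-one; 28 C17 aldehyde
Product: 35 ethyl (2E,5R,6R,7S,8S,9R)-9-[(4R)-4-benzyl-2-oxo-1,3-oxazolidine-3-carbonyl]-6-[(tert-butyldimethylsilyl)oxy]-8-hydroxy-3,5,7,11-tetramethyldodeca-2,10-dienoate, via boron dienolate 33 (not isolated), via boron aldolate 34 (not isolated)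
Conditions: Bu2BOTf, Et3N, CH2Cl2, −78 to 0 °C; 28, −78 to 0 °C; pH 7 buffer, MeOH, 30% H2O2, 0 °C
Reagents that add atoms: none
Why: Evans syn-aldol through the Z-boron dienolate and a chair Zimmerman–Traxler transition state: the (4R)-auxiliary dictates C16 (whose acyl carbon later becomes the CH2OH) and bonding occurs at the α-carbon, while the C17 carbinol centre formed here is later erased by oxidation.

Step 22
Reactants: 35 aldol adduct
Product: 36 ethyl (2E,5R,6R,7S,8R,9S)-6-[(tert-butyldimethylsilyl)oxy]-8-hydroxy-9-(hydroxymethyl)-3,5,7,11-tetramethyldodeca-2,10-dienoate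
Conditions: LiBH4, MeOH (2 equiv), THF, 0 °C
Reagents that add atoms: none
Why: Reductive removal of the auxiliary turns the imide carbonyl into the C16 hydroxymethyl group, and the conjugated ester is reduced far more slowly.

Step 23
Reactants: 36 1,3-diol
Product: 37 ethyl (2E,5R,6R,7S,8R,9S)-6-[(tert-butyldimethylsilyl)oxy]-8-hydroxy-3,5,7,11-tetramethyl-9-({[tri(propan-2-yl)silyl]oxy}methyl)dodeca-2,10-dienoate
Conditions: TIPSCl, imidazole, DMF, 0 °C to rt
Reagents that add atoms: chlorotri(propan-2-yl)silane, CC(C)[Si](Cl)(C(C)C)C(C)C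
Why: The bulky silyl chloride reacts only with the primary hydroxyl of the diol.

Step 24
Reactants: 37 mono-TIPS ether
Product: 38 ethyl (2E,5R,6R,7R,8R,9S)-6-[(tert-butyldimethylsilyl)oxy]-3,5,7,11-tetramethyl-8-[(triethylsilyl)oxy]-9-({[tri(propan-2-yl)silyl]oxy}methyl)dodeca-2,10-dienoate
Conditions: TESOTf, 2,6-lutidine, CH2Cl2, −78 to 0 °C
Reagents that add atoms: triethylsilyl trifluoromethanesulfonate, CC[Si](CC)(CC)OS(=O)(=O)C(F)(F)F
Why: The hindered C17 hydroxyl is masked as the one silyl ether that can later be removed selectively.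

Step 25
Reactants: 38 fully silylated ester
Product: 39 ethyl (2E,5R,6R,7R,8R,9S,10E)-6-[(tert-butyldimethylsilyl)oxy]-12-hydroxy-3,5,7,11-tetramethyl-8-[(triethylsilyl)oxy]-9-({[tri(propan-2-yl)silyl]oxy}methyl)dodeca-2,10-dienoate
Conditions: SeO2 (0.5 equiv), t-BuOOH, CH2Cl2, 0 °C to rt
Reagents that add atoms: selenium dioxide (catalytic oxygen carrier), O=[Se]=O; tert-butyl hydroperoxide, CC(C)(C)OO
Why: Sharpless SeO2/t-BuOOH allylic oxidation (ene reaction then 2,3-sigmatropic shift) attacks the E-methyl group of the electron-rich isobutenyl unit and so gives the E-allylic alcohol (C14=C15 E), while the electron-poor enoate is inert.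

Step 26
Reactants: 39 allylic alcohol
Product: 40 ethyl (2E,5R,6R,7R,8R,9S,10E)-6-[(tert-butyldimethylsilyl)oxy]-3,5,7,11-tetramethyl-12-oxo-8-[(triethylsilyl)oxy]-9-({[tri(propan-2-yl)silyl]oxy}methyl)dodeca-2,10-dienoate
Conditions: MnO2, CH2Cl2, rt
Reagents that add atoms: none
Why: MnO2 allylic oxidation gives the enal without isomerising the trisubstituted alkene; any enal already formed in step 25 is carried along.

**Fragment union and endgame**

Step 27
Reactants: 16 PT-sulfone (fragment B); 40 enal (fragment C)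
Product: 42 ethyl (2E,5R,6R,7R,8R,9S,10E,12E,15S,16Z)-6-[(tert-butyldimethylsilyl)oxy]-17-iodo-3,5,7,11,15-pentamethyl-8-[(triethylsilyl)oxy]-9-({[tri(propan-2-yl)silyl]oxy}methyl)octadeca-2,10,12,16-tetraenoate, via potassium sulfonyl carbanion 41 (not isolated)
Conditions: KHMDS, DME, −60 °C, 15 min; then 40, −60 °C to rt
Reagents that add atoms: none
Why: Julia–Kocienski olefination of the metalated alkyl PT-sulfone with the enal gives the C12=C13 E-alkene through anti addition, Smiles rearrangement and anti elimination.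

Step 28
Reactants: 42 fragment BC ester
Product: 43 ethyl (2E,5R,6R,7S,8R,9S,10E,12E,15S,16Z)-6-[(tert-butyldimethylsilyl)oxy]-8-hydroxy-17-iodo-3,5,7,11,15-pentamethyl-9-({[tri(propan-2-yl)silyl]oxy}methyl)octadeca-2,10,12,16-tetraenoate
Conditions: PPTS (0.2 equiv), MeOH/CH2Cl2 (1:1), 0 °C to rt
Reagents that add atoms: none
Why: Mild acid methanolysis removes the triethylsilyl ether while the far more stable TBS and TIPS ethers stay.

Step 29
Reactants: 43 hydroxy ester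
Product: 44 (2E,5R,6R,7S,8R,9S,10E,12E,15S,16Z)-6-[(tert-butyldimethylsilyl)oxy]-8-hydroxy-17-iodo-3,5,7,11,15-pentamethyl-9-({[tri(propan-2-yl)silyl]oxy}methyl)octadeca-2,10,12,16-tetraenoic acid
Conditions: LiOH, THF/MeOH/H2O (3:1:1), 35 °C; then 0.5 M HCl to pH 4, 0 °C
Reagents that add atoms: lithium hydroxide, [Li+].[OH-]
Why: Saponification of the ethyl ester is done before the base-sensitive lactone is introduced, and no ketone is yet present to epimerise or eliminate.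

Step 30
Reactants: 44 vinyl iodide acid (fragment BC); 7 lactone vinylstannane (fragment A)
Product: 45 (2E,5R,6R,7S,8R,9S,10E,12E,15S,16Z,18E)-6-[(tert-butyldimethylsilyl)oxy]-8-hydroxy-3,5,7,11,15,17-hexamethyl-19-[(2R,3S)-3-methyl-6-oxo-3,6-dihydro-2H-pyran-2-yl]-9-({[tri(propan-2-yl)silyl]oxy}methyl)nonadeca-2,10,12,16,18-pentaenoic acid
Conditions: PdCl2(MeCN)2 (10 mol%), DMF, rt, dark
Reagents that add atoms: none
Why: Stille coupling (oxidative addition of zerovalent palladium into the vinyl iodide, transmetalation, reductive elimination) joins C7–C8 with retention of both alkene geometries under neutral, phosphine-free conditions that the lactone, the acid and the free hydroxyl tolerate.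

Step 31
Reactants: 45 coupled hydroxy acid
Product: 46 (2E,5R,6R,7R,9S,10E,12E,15S,16Z,18E)-6-[(tert-butyldimethylsilyl)oxy]-3,5,7,11,15,17-hexamethyl-19-[(2R,3S)-3-methyl-6-oxo-3,6-dihydro-2H-pyran-2-yl]-8-oxo-9-({[tri(propan-2-yl)silyl]oxy}methyl)nonadeca-2,10,12,16,18-pentaenoic acid
Conditions: Dess–Martin periodinane, pyridine, CH2Cl2, 0 °C to rt
Reagents that add atoms: none
Why: Buffered Dess–Martin oxidation of the only free hydroxyl (C17) gives the ketone without epimerising the now acidic C16 and C18 centres.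

Step 32
Reactants: 46 bis-silyl keto acid
Product: 47 (2E,5R,6R,7R,9S,10E,12E,15S,16Z,18E)-6-hydroxy-9-(hydroxymethyl)-3,5,7,11,15,17-hexamethyl-19-[(2R,3S)-3-methyl-6-oxo-3,6-dihydro-2H-pyran-2-yl]-8-oxononadeca-2,10,12,16,18-pentaenoic acid
Conditions: HF·pyridine, pyridine, THF, 0 °C to rt, 36 h
Reagents that add atoms: none
Why: Pyridine-buffered fluoride desilylation frees the primary and C19 hydroxyls under conditions mild enough to avoid retro-aldol, β-elimination or epimerisation of the β-hydroxy ketone.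

**Compound list**
1 | prop-2-yn-1-ol | C#CCO | starting material
2 | (2E)-3-(tributylstannyl)prop-2-en-1-ol | CCCC[Sn](CCCC)(CCCC)/C=C/CO | intermediate
3 | (2E)-3-(tributylstannyl)prop-2-enal | CCCC[Sn](CCCC)(CCCC)/C=C/C=O | intermediate
4 | (1E,3S,4S)-4-methyl-1-(tributylstannyl)hexa-1,5-dien-3-yl diisopinocampheylborinate | CCCC[Sn](CCCC)(CCCC)/C=C/[C@@H](OB([C@@H]1C[C@@H]2C[C@H]([C@H]1C)C2(C)C)[C@@H]1C[C@@H]2C[C@H]([C@H]1C)C2(C)C)[C@@H](C)C=C | intermediate
5 | (1E,3S,4S)-4-methyl-1-(tributylstannyl)hexa-1,5-dien-3-ol | CCCC[Sn](CCCC)(CCCC)/C=C/[C@@H](O)[C@@H](C)C=C | intermediate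
6 | (1E,3S,4S)-4-methyl-1-(tributylstannyl)hexa-1,5-dien-3-yl prop-2-enoate | CCCC[Sn](CCCC)(CCCC)/C=C/[C@@H](OC(=O)C=C)[C@@H](C)C=C | intermediate
7 | (5S,6S)-5-methyl-6-[(E)-2-(tributylstannyl)ethenyl]-5,6-dihydro-2H-pyran-2-one | CCCC[Sn](CCCC)(CCCC)/C=C/[C@H]1OC(=O)C=C[C@@H]1C | intermediate
8 | (4R)-4-benzyl-3-propanoyl-1,3-oxazolidin-2-one | CCC(=O)N1[C@H](Cc2ccccc2)COC1=O | starting material
9 | sodium (Z)-enolate of 8 | C/C=C(\[O-])N1[C@H](Cc2ccccc2)COC1=O.[Na+] | intermediate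
10 | tert-butyl (3S)-4-[(4R)-4-benzyl-2-oxo-1,3-oxazolidin-3-yl]-3-methyl-4-oxobutanoate | CC(C)(C)OC(=O)C[C@H](C)C(=O)N1[C@H](Cc2ccccc2)COC1=O | intermediate
11 | tert-butyl (3S)-4-hydroxy-3-methylbutanoate | CC(C)(C)OC(=O)C[C@H](C)CO | intermediate
12 | tert-butyl (3S)-3-methyl-4-oxobutanoate | CC(C)(C)OC(=O)C[C@H](C)C=O | intermediate
13 | tert-butyl (3S,4Z)-5-iodo-3-methylhex-4-enoate | C/C(I)=C/[C@@H](C)CC(=O)OC(C)(C)C | intermediate
14 | (3S,4Z)-5-iodo-3-methylhex-4-en-1-ol | C/C(I)=C/[C@@H](C)CCO | intermediate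
15 | 5-{[(3S,4Z)-5-iodo-3-methylhex-4-en-1-yl]sulfanyl}-1-phenyl-1H-tetrazole | C/C(I)=C/[C@@H](C)CCSc1nnnn1-c1ccccc1 | intermediate
16 | 5-{[(3S,4Z)-5-iodo-3-methylhex-4-en-1-yl]sulfonyl}-1-phenyl-1H-tetrazole | C/C(I)=C/[C@@H](C)CCS(=O)(=O)c1nnnn1-c1ccccc1 | intermediate
17 | ethyl 3-methylbut-2-enoate | CCOC(=O)C=C(C)C | starting material
18 | ethyl (2E)-4-bromo-3-methylbut-2-enoate | CCOC(=O)/C=C(\C)CBr | intermediate
19 | (4S)-4-benzyl-3-propanoyl-1,3-oxazolidin-2-one | CCC(=O)N1[C@@H](Cc2ccccc2)COC1=O | starting material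
20 | sodium (Z)-enolate of 19 | C/C=C(\[O-])N1[C@@H](Cc2ccccc2)COC1=O.[Na+] | intermediate
21 | ethyl (2E,5R)-6-[(4S)-4-benzyl-2-oxo-1,3-oxazolidin-3-yl]-3,5-dimethyl-6-oxohex-2-enoate | CCOC(=O)/C=C(\C)C[C@@H](C)C(=O)N1[C@@H](Cc2ccccc2)COC1=O | intermediate
22 | ethyl (2E,5R)-6-hydroxy-3,5-dimethylhex-2-enoate | CCOC(=O)/C=C(\C)C[C@@H](C)CO | intermediate
23 | ethyl (2E,5R)-3,5-dimethyl-6-oxohex-2-enoate | CCOC(=O)/C=C(\C)C[C@@H](C)C=O | intermediate
24 | ethyl (2E,5R,6R,7S)-6-[(diisopinocampheylboranyl)oxy]-3,5,7-trimethylnona-2,8-dienoate | C=C[C@H](C)[C@H](OB([C@@H]1C[C@@H]2C[C@H]([C@H]1C)C2(C)C)[C@@H]1C[C@@H]2C[C@H]([C@H]1C)C2(C)C)[C@H](C)C/C(C)=C/C(=O)OCC | intermediate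
25 | ethyl (2E,5R,6R,7S)-6-hydroxy-3,5,7-trimethylnona-2,8-dienoate | C=C[C@H](C)[C@H](O)[C@H](C)C/C(C)=C/C(=O)OCC | intermediate
26 | ethyl (2E,5R,6R,7S)-6-[(tert-butyldimethylsilyl)oxy]-3,5,7-trimethylnona-2,8-dienoate | C=C[C@H](C)[C@H](O[Si](C)(C)C(C)(C)C)[C@H](C)C/C(C)=C/C(=O)OCC | intermediate
27 | ethyl (2E,5R,6R,7S)-6-[(tert-butyldimethylsilyl)oxy]-8,9-dihydroxy-3,5,7-trimethylnon-2-enoate (both C8 epimers) | OCC(O)[C@H](C)[C@H](O[Si](C)(C)C(C)(C)C)[C@H](C)C/C(C)=C/C(=O)OCC | intermediate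
28 | ethyl (2E,5R,6R,7R)-6-[(tert-butyldimethylsilyl)oxy]-3,5,7-trimethyl-8-oxooct-2-enoate | O=C[C@H](C)[C@H](O[Si](C)(C)C(C)(C)C)[C@H](C)C/C(C)=C/C(=O)OCC | intermediate
29 | 4-methylpent-3-enoic acid | CC(C)=CCC(=O)O | starting material
30 | (4R)-4-benzyl-1,3-oxazolidin-2-one | O=C1N[C@H](Cc2ccccc2)CO1 | starting material
31 | 2,2-dimethylpropanoic 4-methylpent-3-enoic anhydride | CC(C)=CCC(=O)OC(=O)C(C)(C)C | intermediate
32 | (4R)-4-benzyl-3-(4-methylpent-3-enoyl)-1,3-oxazolidin-2-one | CC(C)=CCC(=O)N1[C@H](Cc2ccccc2)COC1=O | intermediate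
33 | dibutylboron (Z)-dienolate of 32 | CC(C)=C/C=C(\OB(CCCC)CCCC)N1[C@H](Cc2ccccc2)COC1=O | intermediate
34 | O8-dibutylboryl aldolate of 35 | CC(C)=C[C@@H](C(=O)N1[C@H](Cc2ccccc2)COC1=O)[C@@H](OB(CCCC)CCCC)[C@H](C)[C@H](O[Si](C)(C)C(C)(C)C)[C@H](C)C/C(C)=C/C(=O)OCC | intermediate
35 | ethyl (2E,5R,6R,7S,8S,9R)-9-[(4R)-4-benzyl-2-oxo-1,3-oxazolidine-3-carbonyl]-6-[(tert-butyldimethylsilyl)oxy]-8-hydroxy-3,5,7,11-tetramethyldodeca-2,10-dienoate | CC(C)=C[C@@H](C(=O)N1[C@H](Cc2ccccc2)COC1=O)[C@@H](O)[C@H](C)[C@H](O[Si](C)(C)C(C)(C)C)[C@H](C)C/C(C)=C/C(=O)OCC | intermediate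
36 | ethyl (2E,5R,6R,7S,8R,9S)-6-[(tert-butyldimethylsilyl)oxy]-8-hydroxy-9-(hydroxymethyl)-3,5,7,11-tetramethyldodeca-2,10-dienoate | CC(C)=C[C@@H](CO)[C@@H](O)[C@H](C)[C@H](O[Si](C)(C)C(C)(C)C)[C@H](C)C/C(C)=C/C(=O)OCC | intermediate
37 | ethyl (2E,5R,6R,7S,8R,9S)-6-[(tert-butyldimethylsilyl)oxy]-8-hydroxy-3,5,7,11-tetramethyl-9-({[tri(propan-2-yl)silyl]oxy}methyl)dodeca-2,10-dienoate | CC(C)=C[C@@H](CO[Si](C(C)C)(C(C)C)C(C)C)[C@@H](O)[C@H](C)[C@H](O[Si](C)(C)C(C)(C)C)[C@H](C)C/C(C)=C/C(=O)OCC | intermediate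
38 | ethyl (2E,5R,6R,7R,8R,9S)-6-[(tert-butyldimethylsilyl)oxy]-3,5,7,11-tetramethyl-8-[(triethylsilyl)oxy]-9-({[tri(propan-2-yl)silyl]oxy}methyl)dodeca-2,10-dienoate | CC(C)=C[C@@H](CO[Si](C(C)C)(C(C)C)C(C)C)[C@@H](O[Si](CC)(CC)CC)[C@H](C)[C@H](O[Si](C)(C)C(C)(C)C)[C@H](C)C/C(C)=C/C(=O)OCC | intermediate
39 | ethyl (2E,5R,6R,7R,8R,9S,10E)-6-[(tert-butyldimethylsilyl)oxy]-12-hydroxy-3,5,7,11-tetramethyl-8-[(triethylsilyl)oxy]-9-({[tri(propan-2-yl)silyl]oxy}methyl)dodeca-2,10-dienoate | OC/C(C)=C/[C@@H](CO[Si](C(C)C)(C(C)C)C(C)C)[C@@H](O[Si](CC)(CC)CC)[C@H](C)[C@H](O[Si](C)(C)C(C)(C)C)[C@H](C)C/C(C)=C/C(=O)OCC | intermediate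
40 | ethyl (2E,5R,6R,7R,8R,9S,10E)-6-[(tert-butyldimethylsilyl)oxy]-3,5,7,11-tetramethyl-12-oxo-8-[(triethylsilyl)oxy]-9-({[tri(propan-2-yl)silyl]oxy}methyl)dodeca-2,10-dienoate | O=C/C(C)=C/[C@@H](CO[Si](C(C)C)(C(C)C)C(C)C)[C@@H](O[Si](CC)(CC)CC)[C@H](C)[C@H](O[Si](C)(C)C(C)(C)C)[C@H](C)C/C(C)=C/C(=O)OCC | intermediate
41 | potassium α-sulfonyl carbanion of 16 | C/C(I)=C/[C@@H](C)C[CH-]S(=O)(=O)c1nnnn1-c1ccccc1.[K+] | intermediate
42 | ethyl (2E,5R,6R,7R,8R,9S,10E,12E,15S,16Z)-6-[(tert-butyldimethylsilyl)oxy]-17-iodo-3,5,7,11,15-pentamethyl-8-[(triethylsilyl)oxy]-9-({[tri(propan-2-yl)silyl]oxy}methyl)octadeca-2,10,12,16-tetraenoate | C/C(I)=C/[C@@H](C)C/C=C/C(C)=C/[C@@H](CO[Si](C(C)C)(C(C)C)C(C)C)[C@@H](O[Si](CC)(CC)CC)[C@H](C)[C@H](O[Si](C)(C)C(C)(C)C)[C@H](C)C/C(C)=C/C(=O)OCC | intermediate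
43 | ethyl (2E,5R,6R,7S,8R,9S,10E,12E,15S,16Z)-6-[(tert-butyldimethylsilyl)oxy]-8-hydroxy-17-iodo-3,5,7,11,15-pentamethyl-9-({[tri(propan-2-yl)silyl]oxy}methyl)octadeca-2,10,12,16-tetraenoate | C/C(I)=C/[C@@H](C)C/C=C/C(C)=C/[C@@H](CO[Si](C(C)C)(C(C)C)C(C)C)[C@@H](O)[C@H](C)[C@H](O[Si](C)(C)C(C)(C)C)[C@H](C)C/C(C)=C/C(=O)OCC | intermediate
44 | (2E,5R,6R,7S,8R,9S,10E,12E,15S,16Z)-6-[(tert-butyldimethylsilyl)oxy]-8-hydroxy-17-iodo-3,5,7,11,15-pentamethyl-9-({[tri(propan-2-yl)silyl]oxy}methyl)octadeca-2,10,12,16-tetraenoic acid | C/C(I)=C/[C@@H](C)C/C=C/C(C)=C/[C@@H](CO[Si](C(C)C)(C(C)C)C(C)C)[C@@H](O)[C@H](C)[C@H](O[Si](C)(C)C(C)(C)C)[C@H](C)C/C(C)=C/C(=O)O | intermediate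
45 | (2E,5R,6R,7S,8R,9S,10E,12E,15S,16Z,18E)-6-[(tert-butyldimethylsilyl)oxy]-8-hydroxy-3,5,7,11,15,17-hexamethyl-19-[(2R,3S)-3-methyl-6-oxo-3,6-dihydro-2H-pyran-2-yl]-9-({[tri(propan-2-yl)silyl]oxy}methyl)nonadeca-2,10,12,16,18-pentaenoic acid | CC(=C/[C@@H](C)C/C=C/C(C)=C/[C@@H](CO[Si](C(C)C)(C(C)C)C(C)C)[C@@H](O)[C@H](C)[C@H](O[Si](C)(C)C(C)(C)C)[C@H](C)C/C(C)=C/C(=O)O)/C=C/[C@H]1OC(=O)C=C[C@@H]1C | intermediate
46 | (2E,5R,6R,7R,9S,10E,12E,15S,16Z,18E)-6-[(tert-butyldimethylsilyl)oxy]-3,5,7,11,15,17-hexamethyl-19-[(2R,3S)-3-methyl-6-oxo-3,6-dihydro-2H-pyran-2-yl]-8-oxo-9-({[tri(propan-2-yl)silyl]oxy}methyl)nonadeca-2,10,12,16,18-pentaenoic acid | CC(=C/[C@@H](C)C/C=C/C(C)=C/[C@@H](CO[Si](C(C)C)(C(C)C)C(C)C)C(=O)[C@H](C)[C@H](O[Si](C)(C)C(C)(C)C)[C@H](C)C/C(C)=C/C(=O)O)/C=C/[C@H]1OC(=O)C=C[C@@H]1C | intermediate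
47 | (2E,5R,6R,7R,9S,10E,12E,15S,16Z,18E)-6-hydroxy-9-(hydroxymethyl)-3,5,7,11,15,17-hexamethyl-19-[(2R,3S)-3-methyl-6-oxo-3,6-dihydro-2H-pyran-2-yl]-8-oxononadeca-2,10,12,16,18-pentaenoic acid | CC(=C/[C@@H](C)C/C=C/C(C)=C/[C@@H](CO)C(=O)[C@H](C)[C@H](O)[C@H](C)C/C(C)=C/C(=O)O)/C=C/[C@H]1OC(=O)C=C[C@@H]1C | target

**Totals**
Total step count: 32. Longest linear sequence: 19 steps (from 17 through steps 13–19 and 21–32). The other branches are 5 steps (fragment A), 7 steps (fragment B) and 1 step (imide 32).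

**Steps most likely to fail, with fallbacks**

Step 25 (late SeO2 allylic oxidation: modest yield, over-oxidation, possible loss of the triethylsilyl group). The fallback sets out from 38 and replaces the oxidation by cleavage and re-olefination. Ozonolysis of the electron-rich isobutenyl alkene (O3, CH2Cl2/pyridine, −78 °C, stopped after one equivalent; PPh3) spares the enoate and gives the aldehyde ethyl (2E,5R,6R,7R,8S,9S)-6-[(tert-butyldimethylsilyl)oxy]-3,5,7-trimethyl-10-oxo-8-[(triethylsilyl)oxy]-9-({[tri(propan-2-yl)silyl]oxy}methyl)dec-2-enoate F1. A Wittig reaction of this aldehyde with the stabilised ylide 2-(triphenylphosphoranylidene)propanal (toluene, 80 °C) rebuilds C14=C15 with E geometry and comes back to the route at 40.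

Step 27 (E/Z ratio of the diene and self-condensation of the PT-sulfone anion). The fallback reverses the polarity of the olefination and sets out from 39 and 14. Appel bromination of 39 (CBr4, PPh3, 2,6-lutidine, CH2Cl2, 0 °C) gives the allylic bromide ethyl (2E,5R,6R,7R,8R,9S,10E)-12-bromo-6-[(tert-butyldimethylsilyl)oxy]-3,5,7,11-tetramethyl-8-[(triethylsilyl)oxy]-9-({[tri(propan-2-yl)silyl]oxy}methyl)dodeca-2,10-dienoate F2. PBu3 in MeCN converts it into the C13 tributylphosphonium bromide of the same skeleton F3. In parallel, Dess–Martin oxidation of 14 gives (3S,4Z)-5-iodo-3-methylhex-4-enal F4. Deprotonation of the phosphonium salt (KOtBu, toluene, 0 °C) and Wittig reaction of the semi-stabilised trialkylphosphonium ylide with the aldehyde is reliably E-selective and comes back to the route at 42.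

Step 30 (hindered Z-trisubstituted vinyl iodide, free acid, possible protodestannylation of 7). The fallback exchanges the roles of the two partners and sets out from 7 and 44. Iododestannylation of 7 (I2, CH2Cl2, 0 °C) gives (5S,6S)-6-[(E)-2-iodoethenyl]-5-methyl-5,6-dihydro-2H-pyran-2-one F5. Stannylation of 44 with Me3SnSnMe3 (Pd(PPh3)4, iPr2NEt, toluene, 80 °C) gives (2E,5R,6R,7S,8R,9S,10E,12E,15S,16Z)-6-[(tert-butyldimethylsilyl)oxy]-8-hydroxy-3,5,7,11,15-pentamethyl-9-({[tri(propan-2-yl)silyl]oxy}methyl)-17-(trimethylstannyl)octadeca-2,10,12,16-tetraenoic acid F6. Stille coupling of this stannane with the unhindered lactone iodide (Pd2(dba)3, AsPh3, NMP, rt) comes back to the route at 45.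

**Further compounds**
F1 | step 25 | ethyl (2E,5R,6R,7R,8S,9S)-6-[(tert-butyldimethylsilyl)oxy]-3,5,7-trimethyl-10-oxo-8-[(triethylsilyl)oxy]-9-({[tri(propan-2-yl)silyl]oxy}methyl)dec-2-enoate | O=C[C@@H](CO[Si](C(C)C)(C(C)C)C(C)C)[C@@H](O[Si](CC)(CC)CC)[C@H](C)[C@H](O[Si](C)(C)C(C)(C)C)[C@H](C)C/C(C)=C/C(=O)OCC
F2 | step 27 | ethyl (2E,5R,6R,7R,8R,9S,10E)-12-bromo-6-[(tert-butyldimethylsilyl)oxy]-3,5,7,11-tetramethyl-8-[(triethylsilyl)oxy]-9-({[tri(propan-2-yl)silyl]oxy}methyl)dodeca-2,10-dienoate | BrC/C(C)=C/[C@@H](CO[Si](C(C)C)(C(C)C)C(C)C)[C@@H](O[Si](CC)(CC)CC)[C@H](C)[C@H](O[Si](C)(C)C(C)(C)C)[C@H](C)C/C(C)=C/C(=O)OCC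
F3 | step 27 | C13 tributylphosphonium bromide of the same skeleton (PBu3 in place of the bromine of F2) | CCCC[P+](CCCC)(CCCC)C/C(C)=C/[C@@H](CO[Si](C(C)C)(C(C)C)C(C)C)[C@@H](O[Si](CC)(CC)CC)[C@H](C)[C@H](O[Si](C)(C)C(C)(C)C)[C@H](C)C/C(C)=C/C(=O)OCC.[Br-]
F4 | step 27 | (3S,4Z)-5-iodo-3-methylhex-4-enal | C/C(I)=C/[C@@H](C)CC=O
F5 | step 30 | (5S,6S)-6-[(E)-2-iodoethenyl]-5-methyl-5,6-dihydro-2H-pyran-2-one | I/C=C/[C@H]1OC(=O)C=C[C@@H]1C
F6 | step 30 | (2E,5R,6R,7S,8R,9S,10E,12E,15S,16Z)-6-[(tert-butyldimethylsilyl)oxy]-8-hydroxy-3,5,7,11,15-pentamethyl-9-({[tri(propan-2-yl)silyl]oxy}methyl)-17-(trimethylstannyl)octadeca-2,10,12,16-tetraenoic acid | C/C(=C/[C@@H](C)C/C=C/C(C)=C/[C@@H](CO[Si](C(C)C)(C(C)C)C(C)C)[C@@H](O)[C@H](C)[C@H](O[Si](C)(C)C(C)(C)C)[C@H](C)C/C(C)=C/C(=O)O)[Sn](C)(C)C
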